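**Retrosynthetic overview**
1. Target 17 ⇐ 15 by invertive C2–O substitution (Mitsunobu) ⇐ dione 14 by exo-face hydride reduction ⇐ enedione 11 by conjugate reduction, with C3 set under thermodynamic control.
2. 11 ⇐ hydrobenzofuranone 10: an acid-mediated shift of the benzylic carbon from O to C closes the cyclopentanone ring of the bicyclo[3.2.1]octane and opens the furan.
3. 10 ⇐ quinone monoketal 9 + (Z)-alkene 8: key step, an enantioselective oxa-(3+2) annulation whose ring-closing bond is the benzylic C–O bond.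
4. 9 ⇐ phenol 5 by oxidative dearomatisation (C–O) ⇐ aldehyde 1 (Dakin, O-allylation/Claisen); 8 ⇐ 6 + 7 (Suzuki–Miyaura).
5. Ring order: six-membered carbocycle (from the arene) → tetrahydrofuran (C–O) → cyclopentanone of the bicycle (furan opened).

In the bicycle, "exo" means on the side of the C8 carbonyl bridge and "endo" on the side of the C6–C7 bridge. The target is (1R,2R,3R,5S,6S,7R), with 2-OH exo, 3-OMe exo, 6-Me endo and 7-aryl exo.

The acid of step 5 is defined as the enantiomer that gives the (3aR) series.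

**Route**

Step 1
Reactants: 1 2,3,4-trimethoxybenzaldehyde
Product: 3 2,3,4-trimethoxyphenol, via aryl formate 2 (not isolated)
Conditions: 3-chloroperbenzoic acid, CH2Cl2, 0 °C to rt; then K2CO3 (cat.), MeOH, rt
Reagents that add atoms: 3-chloroperbenzoic acid, OOC(=O)c1cccc(Cl)c1
Why: Dakin-type Baeyer–Villiger oxidation, in which the electron-rich aryl group migrates to give the aryl formate that is then methanolysed to the phenol; no stereocentre is involved.

Step 2
Reactants: 3 2,3,4-trimethoxyphenol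
Product: 5 6-allyl-2,3,4-trimethoxyphenol, via allyl ether 4 (not isolated)
Conditions: allyl bromide, K2CO3, acetone, reflux; filter, concentrate; then N,N-diethylaniline, 200 °C
Reagents that add atoms: allyl bromide, C=CCBr
Why: Williamson O-allylation followed by aromatic Claisen rearrangement, which delivers the allyl group to the only free ortho position and rearomatises; no stereocentre is involved.

Step 3
Reactants: 6 5-bromo-1,2,3-trimethoxybenzene; 7 (Z)-prop-1-en-1-ylboronic acid
Product: 8 (Z)-1,2,3-trimethoxy-5-(prop-1-en-1-yl)benzene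
Conditions: Pd(PPh3)4 (3 mol%), K2CO3, 1,4-dioxane/H2O, 80 °C
Reagents that add atoms: none
Why: Suzuki–Miyaura coupling, which proceeds with retention of the (Z)-geometry of the alkenylboronic acid.

Step 4
Reactants: 5 6-allyl-2,3,4-trimethoxyphenol
Product: 9 6-allyl-2,3,4,4-tetramethoxycyclohexa-2,5-dien-1-one
Conditions: PhI(OAc)2 (1.1 equiv), MeOH, 0 °C
Reagents that add atoms: methanol, CO
Why: oxidative dearomatisation with a trivalent-iodine reagent, in which methanol adds to the para carbon of the activated phenol to give the p-quinone monoketal (C–O bond formation); any ortho ketal would ionise to the same cation in step 5.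

Step 5
Reactants: 9 6-allyl-2,3,4,4-tetramethoxycyclohexa-2,5-dien-1-one; 8 (Z)-1,2,3-trimethoxy-5-(prop-1-en-1-yl)benzene
Product: 10 (2S,3R,3aR)-5,7-dimethoxy-3-methyl-3a-(prop-2-en-1-yl)-2-(3,4,5-trimethoxyphenyl)-3,3a-dihydro-1-benzofuran-6(2H)-one
Conditions: 1,1,1-trifluoro-N-[4-oxido-2,6-bis(2,4,6-triisopropylphenyl)dinaphtho[2,1-d:1',2'-f][1,3,2]dioxaphosphepin-4-yl]methanesulfonamide (5 mol%, its enantiomer chosen for the 3aR product), 8 (1.5 equiv), toluene, −60 °C
Reagents that add atoms: none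
Why: Proposed new method: the chiral N-triflyl phosphoramide ionises the ketal to a 4-methoxyphenoxonium-type cation held as a contact ion pair with the chiral anion on one face, so the (Z)-alkene attacks the allyl-bearing terminus from the open face with its aryl group stacked under the ring (this sets C3a and C3, methyl trans to allyl), the carbonyl oxygen then traps the benzylic cation faster than bond rotation (ring-closing C–O bond, 2,3-cis), and the released methanol demethylates the oxocarbenium to give the dienone and free the acid; the closest known reaction types are the racemic acid-catalysed quinone monoketal–propenylarene annulation and chiral phosphoric-acid-catalysed (3+2) couplings of quinone monoimines with styrenes.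

Step 6
Reactants: 10 (2S,3R,3aR)-5,7-dimethoxy-3-methyl-3a-(prop-2-en-1-yl)-2-(3,4,5-trimethoxyphenyl)-3,3a-dihydro-1-benzofuran-6(2H)-one
Product: 11 (1S,5R,6S,7R)-1,3-dimethoxy-6-methyl-5-(prop-2-en-1-yl)-7-(3,4,5-trimethoxyphenyl)bicyclo[3.2.1]oct-3-ene-2,8-dione
Conditions: CF3SO3H (10 mol%), CH2Cl2, −40 to 0 °C
Reagents that add atoms: none
Why: acid-catalysed rearrangement of a hydrobenzofuranoid to a bicyclo[3.2.1]octanoid neolignan, in which carbonyl protonation ionises the benzylic C–O bond, the cation rotates and is captured by the methoxy-enol carbon with the aryl group on the open exo side (trans to the endo methyl group), while C5 and C6 are untouched so the ee is kept.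

Step 7
Reactants: 11 (1S,5R,6S,7R)-1,3-dimethoxy-6-methyl-5-(prop-2-en-1-yl)-7-(3,4,5-trimethoxyphenyl)bicyclo[3.2.1]oct-3-ene-2,8-dione
Product: 14 (1S,3R,5S,6S,7R)-1,3-dimethoxy-6-methyl-5-(prop-2-en-1-yl)-7-(3,4,5-trimethoxyphenyl)bicyclo[3.2.1]octane-2,8-dione, via silyl enol ether 12 (not isolated), via C3-epimeric dione 13 (not isolated)
Conditions: [(Ph3P)CuH]6 (5 mol%), PhMe2SiH (1.5 equiv), toluene, rt; then 1 M HCl, THF, 0 °C; then 1,8-diazabicyclo[5.4.0]undec-7-ene (0.2 equiv), CH2Cl2, rt
Reagents that add atoms: none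
Why: copper hydride conjugate reduction (1,4-hydrosilylation) is selective for the enone over the allyl group and the hindered C8 ketone, and hydrolysis followed by base equilibration places the C3 methoxy group exo (equatorial), away from the endo C6 methyl group, under thermodynamic control.

Step 8
Reactants: 14 (1S,3R,5S,6S,7R)-1,3-dimethoxy-6-methyl-5-(prop-2-en-1-yl)-7-(3,4,5-trimethoxyphenyl)bicyclo[3.2.1]octane-2,8-dione
Product: 15 (1R,2S,3R,5S,6S,7R)-2-hydroxy-1,3-dimethoxy-6-methyl-5-(prop-2-en-1-yl)-7-(3,4,5-trimethoxyphenyl)bicyclo[3.2.1]octan-8-one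
Conditions: NaBH4 (1.0 equiv), CeCl3·7H2O (1.0 equiv), MeOH/CH2Cl2, −78 °C
Reagents that add atoms: none
Why: Luche reduction, in which cerium chelated by the three neighbouring oxygens activates the C2 carbonyl over the doubly neopentyl C8 carbonyl and hydride adds from the open exo face to give the endo (equatorial) alcohol, the C2 epimer of the target.

Step 9
Reactants: 15 (1R,2S,3R,5S,6S,7R)-2-hydroxy-1,3-dimethoxy-6-methyl-5-(prop-2-en-1-yl)-7-(3,4,5-trimethoxyphenyl)bicyclo[3.2.1]octan-8-one
Product: 17 (1R,2R,3R,5S,6S,7R)-2-hydroxy-1,3-dimethoxy-6-methyl-5-(prop-2-en-1-yl)-7-(3,4,5-trimethoxyphenyl)bicyclo[3.2.1]octan-8-one, via chloroacetate 16 (not isolated)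
Conditions: ClCH2CO2H (3 equiv), PPh3 (3 equiv), diisopropyl azodicarboxylate (3 equiv), toluene, 0 to 40 °C; then K2CO3 (0.1 equiv), MeOH, 0 °C
Reagents that add atoms: chloroacetic acid, OC(=O)CCl
Why: Mitsunobu inversion, in which chloroacetate displaces the equatorial oxyphosphonium group in an SN2 reaction along the open axial (exo) trajectory, so the new C2–O bond is syn to the C8 bridge as in the target, and the labile chloroacetate is then removed by mild methanolysis.

**Compound list**
1 | 2,3,4-trimethoxybenzaldehyde | COc1ccc(C=O)c(OC)c1OC | starting material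
2 | 2,3,4-trimethoxyphenyl formate | COc1ccc(OC=O)c(OC)c1OC | intermediate
3 | 2,3,4-trimethoxyphenol | COc1ccc(O)c(OC)c1OC | intermediate
4 | 1-(allyloxy)-2,3,4-trimethoxybenzene | C=CCOc1ccc(OC)c(OC)c1OC | intermediate
5 | 6-allyl-2,3,4-trimethoxyphenol | C=CCc1cc(OC)c(OC)c(OC)c1O | intermediate
6 | 5-bromo-1,2,3-trimethoxybenzene | COc1cc(Br)cc(OC)c1OC | starting material
7 | (Z)-prop-1-en-1-ylboronic acid | C/C=C\B(O)O | starting material
8 | (Z)-1,2,3-trimethoxy-5-(prop-1-en-1-yl)benzene | C/C=C\c1cc(OC)c(OC)c(OC)c1 | intermediate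
9 | 6-allyl-2,3,4,4-tetramethoxycyclohexa-2,5-dien-1-one | C=CCC1=CC(OC)(OC)C(OC)=C(OC)C1=O | intermediate
10 | (2S,3R,3aR)-5,7-dimethoxy-3-methyl-3a-(prop-2-en-1-yl)-2-(3,4,5-trimethoxyphenyl)-3,3a-dihydro-1-benzofuran-6(2H)-one (2-aryl and 3-methyl cis, 3-methyl and 3a-allyl trans) | C=CC[C@@]12C=C(OC)C(=O)C(OC)=C1O[C@H](c1cc(OC)c(OC)c(OC)c1)[C@@H]2C | intermediate
11 | (1S,5R,6S,7R)-1,3-dimethoxy-6-methyl-5-(prop-2-en-1-yl)-7-(3,4,5-trimethoxyphenyl)bicyclo[3.2.1]oct-3-ene-2,8-dione (7-aryl exo, 6-methyl endo) | C=CC[C@@]12C=C(OC)C(=O)[C@@](OC)(C1=O)[C@@H](c1cc(OC)c(OC)c(OC)c1)[C@@H]2C | intermediate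
12 | (1R,5S,6S,7R)-2-{[dimethyl(phenyl)silyl]oxy}-1,3-dimethoxy-6-methyl-5-(prop-2-en-1-yl)-7-(3,4,5-trimethoxyphenyl)bicyclo[3.2.1]oct-2-en-8-one | C=CC[C@@]12CC(OC)=C(O[Si](C)(C)c3ccccc3)[C@@](OC)(C1=O)[C@@H](c1cc(OC)c(OC)c(OC)c1)[C@@H]2C | intermediate
13 | (1S,3S,5S,6S,7R)-1,3-dimethoxy-6-methyl-5-(prop-2-en-1-yl)-7-(3,4,5-trimethoxyphenyl)bicyclo[3.2.1]octane-2,8-dione (3-OMe endo) | C=CC[C@@]12C[C@H](OC)C(=O)[C@@](OC)(C1=O)[C@@H](c1cc(OC)c(OC)c(OC)c1)[C@@H]2C | intermediate
14 | (1S,3R,5S,6S,7R)-1,3-dimethoxy-6-methyl-5-(prop-2-en-1-yl)-7-(3,4,5-trimethoxyphenyl)bicyclo[3.2.1]octane-2,8-dione (3-OMe exo) | C=CC[C@@]12C[C@@H](OC)C(=O)[C@@](OC)(C1=O)[C@@H](c1cc(OC)c(OC)c(OC)c1)[C@@H]2C | intermediate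
15 | (1R,2S,3R,5S,6S,7R)-2-hydroxy-1,3-dimethoxy-6-methyl-5-(prop-2-en-1-yl)-7-(3,4,5-trimethoxyphenyl)bicyclo[3.2.1]octan-8-one (2-OH endo) | C=CC[C@@]12C[C@@H](OC)[C@H](O)[C@@](OC)(C1=O)[C@@H](c1cc(OC)c(OC)c(OC)c1)[C@@H]2C | intermediate
16 | (1R,2R,3R,5S,6S,7R)-1,3-dimethoxy-6-methyl-8-oxo-5-(prop-2-en-1-yl)-7-(3,4,5-trimethoxyphenyl)bicyclo[3.2.1]octan-2-yl chloroacetate | C=CC[C@@]12C[C@@H](OC)[C@@H](OC(=O)CCl)[C@@](OC)(C1=O)[C@@H](c1cc(OC)c(OC)c(OC)c1)[C@@H]2C | intermediate
17 | (1R,2R,3R,5S,6S,7R)-2-hydroxy-1,3-dimethoxy-6-methyl-5-(prop-2-en-1-yl)-7-(3,4,5-trimethoxyphenyl)bicyclo[3.2.1]octan-8-one | C=CC[C@@]12C[C@@H](OC)[C@@H](O)[C@@](OC)(C1=O)[C@@H](c1cc(OC)c(OC)c(OC)c1)[C@@H]2C | target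

**Step count and risks**

Total: 9 steps. Longest linear sequence: 8 steps (steps 1, 2, 4, 5, 6, 7, 8, 9); step 3 is a one-step side branch.

The three steps most likely to fail are steps 5, 6 and 9.

Step 5 (the proposed new annulation) may give low ee, or the confined acid may not turn over. The fallback sets out from 9 (with 8) and uses the established racemic acid-catalysed annulation: CF3SO3H (5 mol%) in CH2Cl2 at −40 °C gives racemic 10, that is 10 together with its mirror image (2R,3S,3aS)-5,7-dimethoxy-3-methyl-3a-(prop-2-en-1-yl)-2-(3,4,5-trimethoxyphenyl)-3,3a-dihydro-1-benzofuran-6(2H)-one F1. The two are separated by preparative supercritical-fluid chromatography on an amylose tris(3,5-dimethylphenylcarbamate) phase, and the route is rejoined at 10.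

Step 6 (shift of the benzylic carbon from O to C) may stop at an equilibrium mixture or erode ee through reversal of the first C–C bond. The fallback sets out from 9 (with 8) and bypasses 10 by a Lewis-acid-mediated direct (5+2) cycloaddition: SnCl4 (1.1 equiv), CH2Cl2, −78 to 0 °C. Tin bound to the carbonyl oxygen and the neighbouring methoxy group blocks closure through oxygen, so the benzylic cation is captured by carbon. This gives racemic 11, that is 11 together with its mirror image (1R,5S,6R,7S)-1,3-dimethoxy-6-methyl-5-(prop-2-en-1-yl)-7-(3,4,5-trimethoxyphenyl)bicyclo[3.2.1]oct-3-ene-2,8-dione F2. The racemate is resolved on the same chiral phase, and the route is rejoined at 11.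

Step 9 (Mitsunobu inversion next to a quaternary carbon) may be slow or give the ester with retention. The fallback sets out from 15 and replaces substitution by a redox epimerisation under Oppenauer/Meerwein–Ponndorf–Verley exchange: aluminium triisopropoxide (0.5 equiv), acetone (0.2 equiv), toluene, 80 °C. Hydride shuttles between the alkoxide and small amounts of ketone 14 until the C2 epimers equilibrate. The exo alkoxide can chelate aluminium together with the C8 carbonyl and should be enriched, though the equilibrium ratio is uncertain. 17 is separated, recovered 15 is recycled, and the route is rejoined at 17; no new compound is made.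

**Further compounds**
F1 | step 5 | (2R,3S,3aS)-5,7-dimethoxy-3-methyl-3a-(prop-2-en-1-yl)-2-(3,4,5-trimethoxyphenyl)-3,3a-dihydro-1-benzofuran-6(2H)-one | C=CC[C@]12C=C(OC)C(=O)C(OC)=C1O[C@@H](c1cc(OC)c(OC)c(OC)c1)[C@H]2C
F2 | step 6 | (1R,5S,6R,7S)-1,3-dimethoxy-6-methyl-5-(prop-2-en-1-yl)-7-(3,4,5-trimethoxyphenyl)bicyclo[3.2.1]oct-3-ene-2,8-dione | C=CC[C@]12C=C(OC)C(=O)[C@](OC)(C1=O)[C@H](c1cc(OC)c(OC)c(OC)c1)[C@H]2C
F0 | step 9 | none | none
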